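**Plan**
1. The target is epicatechin-(4β→8)-epiafzelechin. After removal of eight benzyl ethers, the lower 3-OH is traced back to a 3-ketone and then to a 3-formyl-2H-chromene. The cuts follow in this order: O1–C2 and C3–C4 of lower ring C, the C4a–CHO bond, and the interflavan C4–C8 bond.
2. Enabling feature: lower ring C (O1, C2, C3, C4) is fused to ring A at C8a/C4a, and C8, the other neighbour of the O1-bearing C8a, already holds the upper unit. A phenol with a formyl group on C4a therefore maps its oxygen onto O1 and its formyl carbon onto C4, and it can be annulated in one direction only.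
3. Forward order: upper rings A, B and C come intact from (−)-epicatechin. Lower ring A is attached at upper C4 and then formylated. Lower ring C closes last and brings ring B in with the enal.
4. Stereochemistry: upper C2/C3 come from the chiral pool and upper C4 from attack anti to the 3-OBn group. Lower C2 is set by the S-configured aminocatalyst and lower C3 by a bulky hydride that attacks anti to the 2-aryl group.
5. The formyl group that the annulation leaves on C3 is exchanged for oxygen by Baeyer–Villiger oxidation.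

Key step: step 7

Remark: α/β refer to the usual flavan drawing (ring A left, O1 up). Read this way, the SMILES shows 2R,3R (2,3-cis) in both units and a 4β (3,4-trans) interflavan bond. Compounds 1, 5 and 9, the ylide and the amine catalyst are taken as commercial.

Step 1
Reactants: 1 (−)-epicatechin
Product: 2 5,7,3',4'-tetra-O-benzyl-(−)-epicatechin (2R,3R)
Conditions: BnBr, K2CO3, DMF, 0 °C to rt
Reagents that add atoms: benzyl bromide, BrCc1ccccc1
Why: Williamson etherification in which K2CO3 deprotonates only the four phenols, so the secondary 3-OH stays free, and the mild base at low temperature avoids opening of ring C through a quinone methide, which keeps C2 and C3 intact.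

Step 2
Reactants: 2 5,7,3',4'-tetra-O-benzyl-(−)-epicatechin
Product: 3 3,5,7,3',4'-penta-O-benzyl-(−)-epicatechin (2R,3R)
Conditions: NaH, BnBr, n-Bu4NI (cat.), DMF, 0 °C to rt
Reagents that add atoms: benzyl bromide, BrCc1ccccc1
Why: Williamson etherification of the remaining alcohol through its sodium alkoxide, safe for C2 because no free phenol is left to open ring C, and the new benzyl group masks O3, steers the attack at C4 and is removed with the others in the last step.

Step 3
Reactants: 3 3,5,7,3',4'-penta-O-benzyl-(−)-epicatechin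
Product: 4 3,5,7,3',4'-penta-O-benzyl-4β-(2-ethoxyethoxy)epicatechin (2,3-cis, 3,4-trans)
Conditions: DDQ, 2-ethoxyethanol, CH2Cl2, rt
Reagents that add atoms: 2-ethoxyethanol, CCOCCO
Why: Oxidative benzylic C–H etherification in which DDQ abstracts hydride from C4, the position activated by the 5,7-dialkoxy ring A, and the alcohol adds anti to the axial 3-OBn group (4β), a configuration without consequence because C4 is ionised again in step 4.

Step 4
Reactants: 4 3,5,7,3',4'-penta-O-benzyl-4β-(2-ethoxyethoxy)epicatechin; 5 3,5-bis(benzyloxy)phenol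
Product: 6 4β-[2,4-bis(benzyloxy)-6-hydroxyphenyl]-3,5,7,3',4'-penta-O-benzylepicatechin
Conditions: 5 (3 equiv), Me3SiOTf (0.2 equiv), CH2Cl2, −78 to −40 °C
Reagents that add atoms: none
Why: Lewis acid promoted Friedel–Crafts alkylation (SN1 at C4), the reaction type behind 4-arylflavan-3-ols and 4→8 procyanidins, in which the arene enters anti to the 3-OBn group and sets the 4β configuration, reacts at one of its two equivalent carbons next to the hydroxyl because the carbon between the two benzyloxy groups is as shielded as C6 of a benzylated flavan-3-ol, and is kept from double alkylation by its excess while O-alkylation is reversible under the acid.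

Step 5
Reactants: 6 4β-[2,4-bis(benzyloxy)-6-hydroxyphenyl]-3,5,7,3',4'-penta-O-benzylepicatechin
Product: 8 4,6-bis(benzyloxy)-2-hydroxy-3-(3,5,7,3',4'-penta-O-benzylepicatechin-4β-yl)benzaldehyde, via salicyl alcohol 7 (not isolated)
Conditions: MgCl2, Et3N, (CH2O)n, THF, reflux; then 1 M HCl
Reagents that add atoms: paraformaldehyde (reacts as formaldehyde), C=O
Why: Casnati–Skattebøl ortho-formylation in which the magnesium phenoxide delivers bound formaldehyde through a cyclic transition state to the only free ortho carbon to give 7, whose alkoxide passes hydride to a second formaldehyde, so the carbon para to oxygen is not touched and no strong acid meets the C4–aryl bond.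

Step 6
Reactants: 9 4-(benzyloxy)benzaldehyde
Product: 10 (E)-3-[4-(benzyloxy)phenyl]prop-2-enal
Conditions: Ph3P=CHCHO, toluene, 85 °C
Reagents that add atoms: (triphenylphosphoranylidene)acetaldehyde, O=CC=P(c1ccccc1)(c1ccccc1)c1ccccc1
Why: Wittig olefination with a stabilised formyl ylide, which gives the E-enal and adds the two carbons that become lower C3 and the sacrificial formyl group.

Step 7
Reactants: 8 4,6-bis(benzyloxy)-2-hydroxy-3-(3,5,7,3',4'-penta-O-benzylepicatechin-4β-yl)benzaldehyde; 10 (E)-3-[4-(benzyloxy)phenyl]prop-2-enal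
Product: 12 (2R)-5,7-bis(benzyloxy)-2-[4-(benzyloxy)phenyl]-8-(3,5,7,3',4'-penta-O-benzylepicatechin-4β-yl)-2H-chromene-3-carbaldehyde, via enamine 11 (not isolated)
Conditions: 10 (2 equiv), (S)-2-[diphenyl(trimethylsilyloxy)methyl]pyrrolidine (30 mol %), 2-nitrobenzoic acid (30 mol %), 4 Å MS, toluene, rt, dark
Reagents that add atoms: none
Why: The amine and 10 condense to an E-configured, s-trans iminium ion, the phenol oxygen of 8 adds to its β-carbon (oxa-Michael, O1–C2) to give enamine 11, the enamine carbon attacks the neighbouring formyl carbon (aldol, C3–C4), and loss of water followed by hydrolysis releases 12 and the amine. The closest known reaction type is this same amine-catalysed domino oxa-Michael/aldol condensation of salicylaldehydes with cinnamaldehydes to 2-aryl-2H-chromene-3-carbaldehydes, applied here to a 3-substituted 4,6-dialkoxysalicylaldehyde. Lower ring C closes in the aldol event as a 6-(enolexo)-exo-trig cyclisation. C2 is the only new stereocentre: the CPh2(OSiMe3) arm of the S-configured amine covers one face of the planar iminium ion, oxygen arrives at the open Si face of the β-carbon and places the aryl group α (2R) as in the target, and the fixed upper unit turns any minor C2 epimer into a diastereomer that chromatography can remove. The step needs site selectivity and a forward drive: 8 has one phenol, one formyl group and no other free ortho carbon, so only the 4→8-linked skeleton can arise, and the irreversible dehydration drains the reversible oxa-Michael equilibrium. The acid cocatalyst speeds iminium formation and turnover with the electron-rich enal, the sieves take up the water, and work-up at full conversion in the dark limits retro-addition or electrocyclic ring opening that would erode C2.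

Step 8
Reactants: 12 (2R)-2H-chromene-3-carbaldehyde carrying the upper unit at C8
Product: 13 (2R)-5,7-bis(benzyloxy)-2-[4-(benzyloxy)phenyl]-8-(3,5,7,3',4'-penta-O-benzylepicatechin-4β-yl)-2H-chromen-3-yl formate
Conditions: mCPBA (1.1 equiv), CH2Cl2, 0 °C
Reagents that add atoms: 3-chloroperoxybenzoic acid, OOC(=O)c1cccc(Cl)c1
Why: Baeyer–Villiger oxidation of an α,β-unsaturated aldehyde to a vinyl formate, in which the peracid adds to the formyl group and the alkenyl carbon C3, made electron-rich by the oxygens of ring A through the C3=C4 bond, migrates in preference to hydrogen as the aryl group does in electron-rich benzaldehydes, while C2 is not involved and the near-stoichiometric oxidant at 0 °C limits epoxidation of the product.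

Step 9
Reactants: 13 (2R)-2H-chromen-3-yl formate carrying the upper unit at C8
Product: 15 (2R)-5,7-bis(benzyloxy)-2-[4-(benzyloxy)phenyl]-8-(3,5,7,3',4'-penta-O-benzylepicatechin-4β-yl)chroman-3-one, via enol 14 (not isolated)
Conditions: KHCO3 (cat.), MeOH/THF, −10 °C, short; pH 7 buffer quench
Reagents that add atoms: none
Why: Transesterification of an activated enol ester, in which methanol takes over the formyl group under a trace of weak base and enol 14 ketonises by protonation at C4, with low basicity, low temperature and a buffered quench chosen so that the benzylic C2–H next to the ketone is not removed.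

Step 10
Reactants: 15 (2R)-chroman-3-one carrying the upper unit at C8
Product: 16 3,5,7,3',4'-penta-O-benzylepicatechin-(4β→8)-5,7,4'-tri-O-benzylepiafzelechin (lower unit 2R,3R, lower 3-OH free)
Conditions: LiBH(s-Bu)3, LiBr, THF, −78 °C; then H2O
Reagents that add atoms: none
Why: Diastereoselective ketone reduction with a bulky trialkylborohydride, the standard way from 2-arylchroman-3-ones to 2,3-cis-flavan-3-ols, in which the reagent attacks along the equatorial trajectory from the β face opposite to the equatorial 2-aryl group and pushes the hydroxyl into the axial α position (3R, cis to C2), while at −78 °C reduction outruns enolisation.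

Step 11
Reactants: 16 3,5,7,3',4'-penta-O-benzylepicatechin-(4β→8)-5,7,4'-tri-O-benzylepiafzelechin
Product: 17 epicatechin-(4β→8)-epiafzelechin (target)
Conditions: H2 (1 atm), Pd(OH)2/C, THF/MeOH/H2O, rt
Reagents that add atoms: none
Why: Catalytic hydrogenolysis of the seven aryl benzyl ethers and the one alkyl benzyl ether under neutral conditions, as is usual for benzylated procyanidins, with the ring C C–O bonds and the interflavan bond expected to survive at 1 atm and no stereocentre touched.

**Compound list**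
1 | (−)-epicatechin | C1c2c(O)cc(O)cc2O[C@H](c2ccc(O)c(O)c2)[C@@H]1O | starting material
2 | 5,7,3',4'-tetra-O-benzyl-(−)-epicatechin | C1c2c(OCc3ccccc3)cc(OCc3ccccc3)cc2O[C@H](c2ccc(OCc3ccccc3)c(OCc3ccccc3)c2)[C@@H]1O | intermediate
3 | 3,5,7,3',4'-penta-O-benzyl-(−)-epicatechin | C1c2c(OCc3ccccc3)cc(OCc3ccccc3)cc2O[C@H](c2ccc(OCc3ccccc3)c(OCc3ccccc3)c2)[C@@H]1OCc3ccccc3 | intermediate
4 | 3,5,7,3',4'-penta-O-benzyl-4β-(2-ethoxyethoxy)epicatechin | CCOCCO[C@H]1c2c(OCc3ccccc3)cc(OCc3ccccc3)cc2O[C@H](c2ccc(OCc3ccccc3)c(OCc3ccccc3)c2)[C@@H]1OCc3ccccc3 | intermediate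
5 | 3,5-bis(benzyloxy)phenol | Oc1cc(OCc2ccccc2)cc(OCc2ccccc2)c1 | starting material
6 | 4β-[2,4-bis(benzyloxy)-6-hydroxyphenyl]-3,5,7,3',4'-penta-O-benzylepicatechin | Oc1cc(OCc5ccccc5)cc(OCc5ccccc5)c1[C@H]3c4c(OCc5ccccc5)cc(OCc5ccccc5)cc4O[C@H](c4ccc(OCc5ccccc5)c(OCc5ccccc5)c4)[C@@H]3OCc5ccccc5 | intermediate
7 | 4β-[2,4-bis(benzyloxy)-6-hydroxy-5-(hydroxymethyl)phenyl]-3,5,7,3',4'-penta-O-benzylepicatechin (salicyl alcohol, not isolated) | OCc1c(OCc5ccccc5)cc(OCc5ccccc5)c(c1O)[C@H]3c4c(OCc5ccccc5)cc(OCc5ccccc5)cc4O[C@H](c4ccc(OCc5ccccc5)c(OCc5ccccc5)c4)[C@@H]3OCc5ccccc5 | intermediate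
8 | 4,6-bis(benzyloxy)-2-hydroxy-3-(3,5,7,3',4'-penta-O-benzylepicatechin-4β-yl)benzaldehyde | O=Cc1c(OCc5ccccc5)cc(OCc5ccccc5)c(c1O)[C@H]3c4c(OCc5ccccc5)cc(OCc5ccccc5)cc4O[C@H](c4ccc(OCc5ccccc5)c(OCc5ccccc5)c4)[C@@H]3OCc5ccccc5 | intermediate
9 | 4-(benzyloxy)benzaldehyde | O=Cc1ccc(OCc2ccccc2)cc1 | starting material
10 | (E)-3-[4-(benzyloxy)phenyl]prop-2-enal | O=C/C=C/c1ccc(OCc2ccccc2)cc1 | intermediate
11 | E-enamine of the oxa-Michael adduct of 8 and 10 with the S-configured amine, ether carbon configured as C2 of 12 (not isolated) | O=Cc1c(OCc5ccccc5)cc(OCc5ccccc5)c([C@H]3c4c(OCc5ccccc5)cc(OCc5ccccc5)cc4O[C@H](c4ccc(OCc5ccccc5)c(OCc5ccccc5)c4)[C@@H]3OCc5ccccc5)c1O[C@H](c1ccc(OCc5ccccc5)cc1)/C=C/N1CCC[C@H]1C(c1ccccc1)(c1ccccc1)O[Si](C)(C)C | intermediate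
12 | (2R)-5,7-bis(benzyloxy)-2-[4-(benzyloxy)phenyl]-8-(3,5,7,3',4'-penta-O-benzylepicatechin-4β-yl)-2H-chromene-3-carbaldehyde | O(Cc5ccccc5)c1ccc([C@H]2Oc3c(c(OCc5ccccc5)cc(OCc5ccccc5)c3[C@H]3c4c(OCc5ccccc5)cc(OCc5ccccc5)cc4O[C@H](c4ccc(OCc5ccccc5)c(OCc5ccccc5)c4)[C@@H]3OCc5ccccc5)C=C2C=O)cc1 | intermediate
13 | (2R)-2H-chromen-3-yl formate corresponding to 12 | O(Cc5ccccc5)c1ccc([C@H]2Oc3c(c(OCc5ccccc5)cc(OCc5ccccc5)c3[C@H]3c4c(OCc5ccccc5)cc(OCc5ccccc5)cc4O[C@H](c4ccc(OCc5ccccc5)c(OCc5ccccc5)c4)[C@@H]3OCc5ccccc5)C=C2OC=O)cc1 | intermediate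
14 | (2R)-2H-chromen-3-ol corresponding to 13 (enol, not isolated) | O(Cc5ccccc5)c1ccc([C@H]2Oc3c(c(OCc5ccccc5)cc(OCc5ccccc5)c3[C@H]3c4c(OCc5ccccc5)cc(OCc5ccccc5)cc4O[C@H](c4ccc(OCc5ccccc5)c(OCc5ccccc5)c4)[C@@H]3OCc5ccccc5)C=C2O)cc1 | intermediate
15 | (2R)-5,7-bis(benzyloxy)-2-[4-(benzyloxy)phenyl]-8-(3,5,7,3',4'-penta-O-benzylepicatechin-4β-yl)chroman-3-one | O(Cc5ccccc5)c1ccc([C@H]2Oc3c(c(OCc5ccccc5)cc(OCc5ccccc5)c3[C@H]3c4c(OCc5ccccc5)cc(OCc5ccccc5)cc4O[C@H](c4ccc(OCc5ccccc5)c(OCc5ccccc5)c4)[C@@H]3OCc5ccccc5)CC2=O)cc1 | intermediate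
16 | 3,5,7,3',4'-penta-O-benzylepicatechin-(4β→8)-5,7,4'-tri-O-benzylepiafzelechin | O(Cc5ccccc5)c1ccc([C@H]2Oc3c(c(OCc5ccccc5)cc(OCc5ccccc5)c3[C@H]3c4c(OCc5ccccc5)cc(OCc5ccccc5)cc4O[C@H](c4ccc(OCc5ccccc5)c(OCc5ccccc5)c4)[C@@H]3OCc5ccccc5)C[C@H]2O)cc1 | intermediate
17 | epicatechin-(4β→8)-epiafzelechin | Oc1ccc([C@H]2Oc3c(c(O)cc(O)c3[C@H]3c4c(O)cc(O)cc4O[C@H](c4ccc(O)c(O)c4)[C@@H]3O)C[C@H]2O)cc1 | target

Total step count: 11. Longest linear sequence: 10 steps (steps 1–5 and 7–11); step 6 is a one-step side branch.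

**Three steps most likely to fail**

Step 7. The oxa-Michael addition may be slow, because the phenol is buttressed by the upper unit and hydrogen-bonded to a formyl group that two alkoxy groups deactivate. Facial selectivity may also erode through reversible addition over a long reaction time.
- Fallback: the lower unit is completed first on an unhindered phenol and the interflavan bond is made last. The sequence sets out from 5 and uses 10 and 4 from the main route.
- MgCl2/Et3N/(CH2O)n formylation of 5 passes through 3,5-bis(benzyloxy)-2-(hydroxymethyl)phenol F1 to 4,6-bis(benzyloxy)-2-hydroxybenzaldehyde F2.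
- The same amine-catalysed domino reaction with 10 leads through the monomeric enamine F3 to (2R)-5,7-bis(benzyloxy)-2-[4-(benzyloxy)phenyl]-2H-chromene-3-carbaldehyde F4.
- mCPBA gives the 2H-chromen-3-yl formate F5. Methanolysis releases the 2H-chromen-3-ol F6, which ketonises to the (2R)-chroman-3-one F7, and LiBH(s-Bu)3 gives 5,7,4'-tri-O-benzyl-(−)-epiafzelechin F8.
- An excess of F8 is then coupled with 4 under Me3SiOTf at −78 °C, the established C4→C8 Friedel–Crafts coupling of benzylated flavan-3-ols. This comes back to the route at 16.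

Step 8. The electron-rich enol formate double bond may be epoxidised as it forms, hydrogen may migrate instead of the alkenyl carbon, or the alkoxy-rich arenes may be oxidised.
- Fallback: the formyl carbon is removed by a Curtius degradation instead of an oxygen insertion. The sequence sets out from 12.
- Pinnick oxidation (NaClO2, NaH2PO4, 2-methylbut-2-ene) gives the 2H-chromene-3-carboxylic acid F9.
- (PhO)2P(O)N3/Et3N in toluene gives the acyl azide F10, which on warming loses nitrogen to the 3-isocyanato-2H-chromene F11.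
- Dilute aqueous HCl in THF hydrolyses F11 with loss of CO2 and ammonia. This sequence is the usual access to chroman-3-ones from 2H-chromene-3-carboxylic acids; it comes back at 15 and bypasses 13 and 14.

Step 9. The freshly released ketone may enolise towards C2 during ester cleavage or on silica, which would scramble the lower C2 configuration.
- Fallback: the ketone is avoided altogether and C3 is set by hydrogenation. The sequence sets out from 13.
- H2 over Pd(OH)2/C in THF/EtOAc should add syn to the C3=C4 bond from the β face, opposite to the pseudoaxial 2-aryl group, as in the classical reduction of flav-3-enes and flavylium salts to 2,3-cis-flavans.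
- The same operation removes the eight benzyl groups and gives epicatechin-(4β→8)-(3-O-formylepiafzelechin) F12.
- KHCO3-catalysed methanolysis under argon then cleaves the formate and comes back to the route at 17.

**Further compounds**
F1 | step 7 | 3,5-bis(benzyloxy)-2-(hydroxymethyl)phenol | OCc1c(O)cc(OCc2ccccc2)cc1OCc1ccccc1
F2 | step 7 | 4,6-bis(benzyloxy)-2-hydroxybenzaldehyde | O=Cc1c(O)cc(OCc2ccccc2)cc1OCc1ccccc1
F3 | step 7 | E-enamine of the oxa-Michael adduct of F2 and 10 with the S-configured amine | O=Cc1c(OCc5ccccc5)cc(OCc5ccccc5)cc1O[C@H](c1ccc(OCc5ccccc5)cc1)/C=C/N1CCC[C@H]1C(c1ccccc1)(c1ccccc1)O[Si](C)(C)C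
F4 | step 7 | (2R)-5,7-bis(benzyloxy)-2-[4-(benzyloxy)phenyl]-2H-chromene-3-carbaldehyde | O(Cc5ccccc5)c1ccc([C@H]2Oc3cc(OCc5ccccc5)cc(OCc5ccccc5)c3C=C2C=O)cc1
F5 | step 7 | (2R)-5,7-bis(benzyloxy)-2-[4-(benzyloxy)phenyl]-2H-chromen-3-yl formate | O(Cc5ccccc5)c1ccc([C@H]2Oc3cc(OCc5ccccc5)cc(OCc5ccccc5)c3C=C2OC=O)cc1
F6 | step 7 | (2R)-5,7-bis(benzyloxy)-2-[4-(benzyloxy)phenyl]-2H-chromen-3-ol | O(Cc5ccccc5)c1ccc([C@H]2Oc3cc(OCc5ccccc5)cc(OCc5ccccc5)c3C=C2O)cc1
F7 | step 7 | (2R)-5,7-bis(benzyloxy)-2-[4-(benzyloxy)phenyl]chroman-3-one | O(Cc5ccccc5)c1ccc([C@H]2Oc3cc(OCc5ccccc5)cc(OCc5ccccc5)c3CC2=O)cc1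
F8 | step 7 | 5,7,4'-tri-O-benzyl-(−)-epiafzelechin (2R,3R) | O(Cc5ccccc5)c1ccc([C@H]2Oc3cc(OCc5ccccc5)cc(OCc5ccccc5)c3C[C@H]2O)cc1
F9 | step 8 | (2R)-2H-chromene-3-carboxylic acid corresponding to 12 | O(Cc5ccccc5)c1ccc([C@H]2Oc3c(c(OCc5ccccc5)cc(OCc5ccccc5)c3[C@H]3c4c(OCc5ccccc5)cc(OCc5ccccc5)cc4O[C@H](c4ccc(OCc5ccccc5)c(OCc5ccccc5)c4)[C@@H]3OCc5ccccc5)C=C2C(=O)O)cc1
F10 | step 8 | (2R)-2H-chromene-3-carbonyl azide corresponding to F9 | O(Cc5ccccc5)c1ccc([C@H]2Oc3c(c(OCc5ccccc5)cc(OCc5ccccc5)c3[C@H]3c4c(OCc5ccccc5)cc(OCc5ccccc5)cc4O[C@H](c4ccc(OCc5ccccc5)c(OCc5ccccc5)c4)[C@@H]3OCc5ccccc5)C=C2C(=O)N=[N+]=[N-])cc1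
F11 | step 8 | (2R)-3-isocyanato-2H-chromene corresponding to F10 | O(Cc5ccccc5)c1ccc([C@H]2Oc3c(c(OCc5ccccc5)cc(OCc5ccccc5)c3[C@H]3c4c(OCc5ccccc5)cc(OCc5ccccc5)cc4O[C@H](c4ccc(OCc5ccccc5)c(OCc5ccccc5)c4)[C@@H]3OCc5ccccc5)C=C2N=C=O)cc1
F12 | step 9 | epicatechin-(4β→8)-(3-O-formylepiafzelechin) | Oc1ccc([C@H]2Oc3c(c(O)cc(O)c3[C@H]3c4c(O)cc(O)cc4O[C@H](c4ccc(O)c(O)c4)[C@@H]3O)C[C@H]2OC=O)cc1
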